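**Plan** (side chain numbered C1' at the benzylic CH2 to C16')
1. Retrosynthesis: after removal of two aryl silyl ethers, the chain is cut at C10'–C11' (alkenyl CH to carbinol carbon). This gives an (E)-alkenylboronic ester of the aryl-C12 chain and the hindered benzoate of sulcatol, and the C11'–O bond is read as a C–B bond.
2. The boronic ester is cut at C10'–B (alkyne hydroboration), C8'–C9' (allylic bromide + ethynyl Grignard), C8'–O (allylic oxidation of a geranyl group) and aryl–C1' (aryl Grignard + geranyl bromide). The bromohydroquinone comes from 4-hydroxy-3-methylbenzaldehyde.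
3. Forward: the benzene ring is bought and no ring is formed. The chain is joined in the order arene, C10 (geranyl), C2 (ethynyl), boron, C8 (sulcatyl), and desilylation comes last.
4. Enabling feature: C11' is a tertiary carbinol carbon bearing CH3, an unbranched CH2 and the sp2 carbon C10'. Its secondary methyl-carbinol precursor can be lithiated alpha to oxygen, so the normally electrophilic carbinol carbon becomes a carbanion and takes the likewise nucleophilic alkenyl carbon from boron by a 1,2-shift.
5. Stereochemistry: C11' (S) comes from (R)-sulcatol by inversion (Mitsunobu), retention (lithiation, borylation), inversion (1,2-shift) and retention (oxidation). 2'E comes from geranyl bromide, 6'E from the E-selective SeO2 oxidation, and 9'E from syn hydroboration.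

Key step: step 10

Assumption: (R)-(−)-sulcatol of high enantiomeric purity is taken as a catalogue compound; both enantiomers are also accessible from racemic sulcatol by lipase-catalysed acylation.

Step 1
Reactants: 1 4-hydroxy-3-methylbenzaldehyde
Product: 2 3-bromo-4-hydroxy-5-methylbenzaldehyde
Conditions: Br2 (1.05 equiv), AcOH, rt
Reagents that add atoms: bromine, BrBr
Why: Electrophilic aromatic bromination, in which the free phenol directs to its only open ortho position (C5), because the para position holds the formyl group and the other ortho position the methyl group.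

Step 2
Reactants: 2 3-bromo-4-hydroxy-5-methylbenzaldehyde
Product: 4 2-bromo-6-methylbenzene-1,4-diol, via aryl formate 3 (not isolated)
Conditions: 30% H2O2 (1.2 equiv), aq. NaOH, 0 °C → rt, N2; then 2 M HCl
Reagents that add atoms: hydrogen peroxide, OO
Why: Dakin oxidation: hydroperoxide adds to the aldehyde of the electron-rich para-hydroxyaryl system, aryl migration gives formate 3, and this is saponified in the same flask, while the C–Br bond is inert to these conditions.

Step 3
Reactants: 4 2-bromo-6-methylbenzene-1,4-diol
Product: 5 1-bromo-3-methyl-2,5-bis(triisopropylsilyloxy)benzene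
Conditions: TIPSOTf (2.4 equiv), 2,6-lutidine (3 equiv), CH2Cl2, 0 °C → rt
Reagents that add atoms: triisopropylsilyl triflate, CC(C)[Si](C(C)C)(C(C)C)OS(=O)(=O)C(F)(F)F
Why: Silyl ether formation with the silyl triflate, which is reactive enough for the hydroxyl flanked by Br and CH3; TIPS ethers should stand Grignard and organolithium reagents, SeO2 and perborate, and leave with fluoride at the end without acid.

Step 4
Reactants: 5 1-bromo-3-methyl-2,5-bis(triisopropylsilyloxy)benzene; 6 geranyl bromide [(2E)-1-bromo-3,7-dimethylocta-2,6-diene]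
Product: 8 1-[(2E)-3,7-dimethylocta-2,6-dienyl]-3-methyl-2,5-bis(triisopropylsilyloxy)benzene, via arylmagnesium bromide 7 (not isolated)
Conditions: Mg turnings, LiCl, THF, rt; then CuI (10 mol %), 6, −20 → 0 °C
Reagents that add atoms: none
Why: Magnesium insertion followed by copper-catalysed allylic substitution of a Grignard reagent, which should occur at the primary carbon of 6 (attack at the fully substituted C3 by a hindered aryl copper species is disfavoured) with the 2E geometry kept, and the magnesium reagent is chosen over the lithium one to avoid O-to-C silyl migration (retro-Brook rearrangement).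

Step 5
Reactants: 8 geranyl arene
Product: 9 (2E,6E)-2,6-dimethyl-8-[3-methyl-2,5-bis(triisopropylsilyloxy)phenyl]octa-2,6-dien-1-ol
Conditions: SeO2 (0.3 equiv), t-BuOOH (decane, 2.5 equiv), salicylic acid (0.1 equiv), CH2Cl2, 0 °C → rt, stopped at partial conversion, recovered 8 recycled
Reagents that add atoms: selenium dioxide, O=[Se]=O (catalytic oxygen carrier); tert-butyl hydroperoxide, CC(C)(C)OO (terminal oxidant)
Why: Riley-type allylic oxidation with catalytic SeO2 (ene reaction, then [2,3]-sigmatropic shift), which attacks the exposed terminal trisubstituted alkene at its E-methyl group and so sets the 6'E geometry, whereas the inner alkene lies next to the bulky ortho-silyloxy arene.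

Step 6
Reactants: 9 allylic alcohol
Product: 10 1-[(2E,6E)-8-bromo-3,7-dimethylocta-2,6-dienyl]-3-methyl-2,5-bis(triisopropylsilyloxy)benzene
Conditions: CBr4, PPh3, CH2Cl2, −20 → 0 °C
Reagents that add atoms: carbon tetrabromide, BrC(Br)(Br)Br
Why: Appel reaction, an SN2 displacement at the primary allylic carbon under nearly neutral conditions, so that neither allylic transposition nor silyl ether loss is expected.

Step 7
Reactants: 10 allylic bromide
Product: 11 1-[(2E,6E)-3,7-dimethyldeca-2,6-dien-9-ynyl]-3-methyl-2,5-bis(triisopropylsilyloxy)benzene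
Conditions: HC≡CMgBr (0.5 M in THF, 3 equiv), CuI (15 mol %), THF, 0 °C → rt
Reagents that add atoms: ethynylmagnesium bromide, C#C[Mg]Br
Why: Copper-catalysed coupling of an alkynyl Grignard reagent with a primary allylic bromide, which gives skipped 1,4-enynes by substitution at the CH2 terminus, and the excess of the acetylide suppresses a second alkylation.

Step 8
Reactants: 11 skipped enyne
Product: 13 2-{(1E,4E,8E)-4,8-dimethyl-10-[3-methyl-2,5-bis(triisopropylsilyloxy)phenyl]deca-1,4,8-trienyl}-5,5-dimethyl-1,3,2-dioxaborinane, via alkenyl catechol boronate 12 (not isolated)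
Conditions: catecholborane (1.3 equiv), Cy2BH (10 mol %), THF, rt; then neopentyl glycol (1.5 equiv), rt
Reagents that add atoms: catecholborane, B1Oc2ccccc2O1; neopentyl glycol, OCC(C)(C)CO
Why: Dicyclohexylborane-catalysed hydroboration of a terminal alkyne with catecholborane (syn, anti-Markovnikov, hence 9'E; trisubstituted alkenes do not react at room temperature), followed by transesterification to the unhindered neopentyl glycol ester that the next step needs.

Step 9
Reactants: 14 (R)-(−)-sulcatol [(2R)-6-methylhept-5-en-2-ol]
Product: 15 (2S)-6-methylhept-5-en-2-yl 2,4,6-triisopropylbenzoate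
Conditions: 2,4,6-i-Pr3C6H2CO2H, PPh3, DIAD, THF, 0 °C → rt
Reagents that add atoms: 2,4,6-triisopropylbenzoic acid, CC(C)c1cc(C(C)C)c(C(=O)O)c(C(C)C)c1
Why: Mitsunobu esterification, whose SN2 course inverts C2 cleanly for an unhindered methyl carbinol and turns the R alcohol into the S ester, and the hindered aroyl group later shields the carbonyl from s-BuLi.

Step 10
Reactants: 15 (S)-sulcatyl 2,4,6-triisopropylbenzoate; 13 (E)-alkenylboronic acid neopentyl glycol ester
Product: 19 (6S,7E,10E,14E)-2,6,10,14-tetramethyl-16-[3-methyl-2,5-bis(triisopropylsilyloxy)phenyl]hexadeca-2,7,10,14-tetraen-6-ol, via lithiated benzoate 16 (not isolated), via lithium boronate complex 17 (not isolated), via tertiary allylic boronic ester 18 (not isolated)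
Conditions: 15 (1.6 equiv), s-BuLi (1.5 equiv), TMEDA (6 equiv), CPME, −60 °C; then 13 (1.0 equiv), −60 °C → rt → 40 °C; then NaBO3·4H2O, THF–H2O, rt
Reagents that add atoms: sodium perborate (tetrahydrate), [Na+].[Na+].O[B-]1(O)OO[B-](O)(O)OO1
Why: s-BuLi·TMEDA, held by the benzoate carbonyl, removes the C–H alpha to oxygen of 15 with retention and gives the configurationally stable tertiary organolithium 16, which adds with retention to the vacant boron orbital of 13 to give boronate complex 17; on warming, the E-alkenyl carbon shifts from boron to carbon antiperiplanar to the leaving triisopropylbenzoate (invertive 1,2-metallate rearrangement), which forms the C10'–C11' bond in 18, and perborate then exchanges C–B for C–OH with retention. The closest known reaction type is the lithiation–borylation–oxidation of enantioenriched secondary dialkyl 2,4,6-triisopropylbenzoates with neopentyl glycol boronic esters, and alkenyl groups are established migrating groups in such 1,2-shifts. No ring is closed. The one new stereocentre C11' is controlled by the substrate alone, since every event is stereospecific (retention, retention, inversion, retention), so that (S)-15 should give (S)-19, and the migrating sp2 carbon keeps the 9'E geometry. The step needs alpha-lithiation rather than allylic deprotonation of 15 (secured by the carbonyl-directed deprotonation and the small CH3 and CH2 flanks of the methyl carbinol, while the 4-pentenyl-type organolithium has no favourable cyclisation mode), attack at boron rather than proton abstraction from the doubly allylic C8'H2 of 13 (secured by the unhindered, Lewis-acidic neopentyl glycol ester at −60 °C and by keeping 15 in excess over s-BuLi so that no free base meets 13), and carbon rather than oxygen migration (secured by the high migratory aptitude of the alkenyl group and the good benzoate leaving group). In one flask the step thus joins two carbons of like (nucleophilic) polarity and delivers the C–C bond, the tertiary stereocentre, the C–O bond and the intact E-alkene.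

Step 11
Reactants: 19 bis-TIPS ether of the target
Product: 20 2-[(2E,6E,9E,11S)-11-hydroxy-3,7,11,15-tetramethylhexadeca-2,6,9,14-tetraenyl]-6-methylbenzene-1,4-diol (target)
Conditions: TBAF (2.5 equiv), AcOH (2.5 equiv), THF, 0 °C → rt, Ar, degassed work-up
Reagents that add atoms: none
Why: Fluoride-induced cleavage of aryl silyl ethers, fast because phenoxide is a good leaving group on silicon, and buffered with acetic acid under argon so that the tertiary allylic alcohol (no acid, no ionisation or chroman formation), the skipped diene and the oxidisable hydroquinone survive.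

**Compound list**
1 | 4-hydroxy-3-methylbenzaldehyde | Cc1cc(C=O)ccc1O | starting material
2 | 3-bromo-4-hydroxy-5-methylbenzaldehyde | Cc1cc(C=O)cc(Br)c1O | intermediate
3 | 3-bromo-4-hydroxy-5-methylphenyl formate | Cc1cc(OC=O)cc(Br)c1O | intermediate
4 | 2-bromo-6-methylbenzene-1,4-diol | Cc1cc(O)cc(Br)c1O | intermediate
5 | 1-bromo-3-methyl-2,5-bis(triisopropylsilyloxy)benzene | Cc1cc(O[Si](C(C)C)(C(C)C)C(C)C)cc(Br)c1O[Si](C(C)C)(C(C)C)C(C)C | intermediate
6 | geranyl bromide | CC(C)=CCC/C(C)=C/CBr | starting material
7 | [3-methyl-2,5-bis(triisopropylsilyloxy)phenyl]magnesium bromide | Cc1cc(O[Si](C(C)C)(C(C)C)C(C)C)cc([Mg]Br)c1O[Si](C(C)C)(C(C)C)C(C)C | intermediate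
8 | geranyl arene (bis-TIPS ether of 2-geranyl-6-methylhydroquinone) | CC(C)=CCC/C(C)=C/Cc1cc(O[Si](C(C)C)(C(C)C)C(C)C)cc(C)c1O[Si](C(C)C)(C(C)C)C(C)C | intermediate
9 | (2E,6E)-8'-allylic alcohol | OC/C(C)=C/CC/C(C)=C/Cc1cc(O[Si](C(C)C)(C(C)C)C(C)C)cc(C)c1O[Si](C(C)C)(C(C)C)C(C)C | intermediate
10 | (2E,6E)-8'-allylic bromide | BrC/C(C)=C/CC/C(C)=C/Cc1cc(O[Si](C(C)C)(C(C)C)C(C)C)cc(C)c1O[Si](C(C)C)(C(C)C)C(C)C | intermediate
11 | skipped (2E,6E)-dien-9-yne | C#CC/C(C)=C/CC/C(C)=C/Cc1cc(O[Si](C(C)C)(C(C)C)C(C)C)cc(C)c1O[Si](C(C)C)(C(C)C)C(C)C | intermediate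
12 | (E)-alkenyl catechol boronate | B1(Oc2ccccc2O1)/C=C/C/C(C)=C/CC/C(C)=C/Cc3cc(O[Si](C(C)C)(C(C)C)C(C)C)cc(C)c3O[Si](C(C)C)(C(C)C)C(C)C | intermediate
13 | (E)-alkenylboronic acid neopentyl glycol ester | CC1(C)COB(OC1)/C=C/C/C(C)=C/CC/C(C)=C/Cc2cc(O[Si](C(C)C)(C(C)C)C(C)C)cc(C)c2O[Si](C(C)C)(C(C)C)C(C)C | intermediate
14 | (R)-sulcatol | CC(C)=CCC[C@@H](C)O | starting material
15 | (S)-sulcatyl 2,4,6-triisopropylbenzoate | CC(C)=CCC[C@H](C)OC(=O)c1c(C(C)C)cc(C(C)C)cc1C(C)C | intermediate
16 | (S)-2-lithio-6-methylhept-5-en-2-yl 2,4,6-triisopropylbenzoate | CC(C)=CCC[C@]([Li])(C)OC(=O)c1c(C(C)C)cc(C(C)C)cc1C(C)C | intermediate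
17 | lithium boronate complex of 16 and 13 | [Li+].CC(C)=CCC[C@](C)(OC(=O)c1c(C(C)C)cc(C(C)C)cc1C(C)C)[B-]2(OCC(C)(C)CO2)/C=C/C/C(C)=C/CC/C(C)=C/Cc3cc(O[Si](C(C)C)(C(C)C)C(C)C)cc(C)c3O[Si](C(C)C)(C(C)C)C(C)C | intermediate
18 | (R)-tertiary allylic boronic acid neopentyl glycol ester | CC(C)=CCC[C@](C)(B1OCC(C)(C)CO1)/C=C/C/C(C)=C/CC/C(C)=C/Cc2cc(O[Si](C(C)C)(C(C)C)C(C)C)cc(C)c2O[Si](C(C)C)(C(C)C)C(C)C | intermediate
19 | (S)-tertiary allylic alcohol, bis-TIPS ether of the target | CC(C)=CCC[C@](C)(O)/C=C/C/C(C)=C/CC/C(C)=C/Cc1cc(O[Si](C(C)C)(C(C)C)C(C)C)cc(C)c1O[Si](C(C)C)(C(C)C)C(C)C | intermediate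
20 | 2-[(2E,6E,9E,11S)-11-hydroxy-3,7,11,15-tetramethylhexadeca-2,6,9,14-tetraenyl]-6-methylbenzene-1,4-diol | CC(C)=CCC[C@](C)(O)/C=C/C/C(C)=C/CC/C(C)=C/Cc1cc(O)cc(C)c1O | target

Total steps: 11. Longest linear sequence: 10 (steps 1–8, 10, 11).

**Steps most likely to fail**

Step 10.
- What may go wrong: slow or incomplete alpha-lithiation of the unactivated benzoate; proton transfer from the doubly allylic CH2 to the organolithium in competition with boronate formation; or a 1,3-borotropic shift of the allylic boronic ester before oxidation.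
- Fallback (sets out from 11, comes back at 19): the carbanion is moved to an allylic position, where lithiation is much easier, and the homoprenyl group becomes the migrating group. Hydrozirconation of 11 (Cp2ZrHCl), transmetalation to zinc (Me2Zn) and addition to acetaldehyde catalysed by a chiral amino alcohol should give the (R,E)-allylic alcohol F1. Carbamoylation with i-Pr2NCOCl should give the N,N-diisopropylcarbamate F2. The partner, 4-methylpent-3-enylboronic acid pinacol ester F3, is made from commercial 5-bromo-2-methylpent-2-ene (Mg, then i-PrOBpin). Lithiation of F2 (s-BuLi, TMEDA, Et2O, −78 °C), addition of F3 and warming should give, by the same retention/inversion course, the tertiary allylic pinacol boronic ester F4. Perborate oxidation of F4 leads to 19.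

Step 5.
- What may go wrong: poor site selectivity between the two trisubstituted alkenes and the benzylic-allylic C1'H2, over-oxidation to the enal stage, or low conversion.
- Fallback (sets out from 5 by way of 7, comes back at 9): the oxidation is moved to commercial geranyl acetate, whose acetoxy group deactivates the nearer alkene. SeO2/t-BuOOH should give (2E,6E)-8-hydroxygeranyl acetate F5. TBSCl/imidazole gives the silyl ether acetate F6, K2CO3/MeOH the allylic alcohol F7, and CBr4/PPh3 the allylic bromide F8. Copper-catalysed coupling of F8 with the Grignard reagent 7 gives the aryl-geranyl TBS ether F9. Catalytic CSA in MeOH at 0 °C then removes the alkyl TBS group selectively beside the acid-stable aryl TIPS ethers to give 9.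

Step 7.
- What may go wrong: attack at the gamma carbon (SN2′), a second alkylation of the acetylide, or base-induced isomerisation of the skipped enyne into conjugation.
- Fallback (sets out from 10, comes back at 11): Stille coupling of 10 with commercial tributyl(ethynyl)stannane [Pd2(dba)3, P(2-furyl)3, THF, rt]. This runs under neutral conditions through a π-allylpalladium species and should form the C–C bond at the less hindered CH2 terminus. New compounds on this way: none F0.

**Further compounds**
F1 | step 10 | (2R,3E,6E,10E)-6,10-dimethyl-12-[3-methyl-2,5-bis(triisopropylsilyloxy)phenyl]dodeca-3,6,10-trien-2-ol | C[C@@H](O)/C=C/C/C(C)=C/CC/C(C)=C/Cc1cc(O[Si](C(C)C)(C(C)C)C(C)C)cc(C)c1O[Si](C(C)C)(C(C)C)C(C)C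
F2 | step 10 | N,N-diisopropylcarbamate of F1 | C[C@@H](OC(=O)N(C(C)C)C(C)C)/C=C/C/C(C)=C/CC/C(C)=C/Cc1cc(O[Si](C(C)C)(C(C)C)C(C)C)cc(C)c1O[Si](C(C)C)(C(C)C)C(C)C
F3 | step 10 | 4-methylpent-3-enylboronic acid pinacol ester | CC(C)=CCCB1OC(C)(C)C(C)(C)O1
F4 | step 10 | (R)-tertiary allylic boronic acid pinacol ester | CC(C)=CCC[C@](C)(B1OC(C)(C)C(C)(C)O1)/C=C/C/C(C)=C/CC/C(C)=C/Cc2cc(O[Si](C(C)C)(C(C)C)C(C)C)cc(C)c2O[Si](C(C)C)(C(C)C)C(C)C
F5 | step 5 | (2E,6E)-8-hydroxygeranyl acetate | OC/C(C)=C/CC/C(C)=C/COC(C)=O
F6 | step 5 | (2E,6E)-8-(tert-butyldimethylsilyloxy)geranyl acetate | CC(C)(C)[Si](C)(C)OC/C(C)=C/CC/C(C)=C/COC(C)=O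
F7 | step 5 | (2E,6E)-8-(tert-butyldimethylsilyloxy)geraniol | CC(C)(C)[Si](C)(C)OC/C(C)=C/CC/C(C)=C/CO
F8 | step 5 | (2E,6E)-8-(tert-butyldimethylsilyloxy)geranyl bromide | CC(C)(C)[Si](C)(C)OC/C(C)=C/CC/C(C)=C/CBr
F9 | step 5 | TBS ether of 9 | CC(C)(C)[Si](C)(C)OC/C(C)=C/CC/C(C)=C/Cc1cc(O[Si](C(C)C)(C(C)C)C(C)C)cc(C)c1O[Si](C(C)C)(C(C)C)C(C)C
F0 | step 7 | none | none
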